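## Retrosynthetic overview

1. Ring numbering used throughout: C1 = carbinol with the free OH, C2=C3(CH3), C4 = ester carbinol, C5, C6=C7(CH3), C8–C10 = CH2, C11 = C(CH3)2. The target comes from the macrocyclic 1,4-diol by O4-selective acylation with 4-acetoxybenzoyl chloride and phenol deacetylation.
2. The diol comes from a cycloundeca-2,6,9-triene (diimide saturation of C9=C10, desilylation), which comes from an acyclic (2Z,6Z)-allenyl allylic alcohol by C1–C11 closure: a redox-neutral iridium-catalysed cycloisomerisation (alcohol to transient enal, allene to allyliridium, γ-addition).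
3. Enabling feature: C1 is a secondary carbinol bonded to the quaternary C11(CH3)2, whose other neighbours C10 and C9 are plain CH2 groups. This is the retron of a carbonyl reverse prenylation, so a C9=C10=C11 allene is a latent tertiary nucleophile. The Z olefins C2=C3 and C6=C7 fold the chain so that C1 meets C11.
4. The acyclic precursor comes from a butenolide (temporary five-membered ring O4–C1(=O)–C2=C3–C4 that locks 2Z), made from an (S)-α-hydroxy methyl ketone and Ph3P=C=C=O. The ketone comes from an (S)-epoxy ketal (hydrolytic kinetic resolution) and a (Z)-alkenylmagnesium built from propargyl alcohol (anti-carbomagnesiation sets 6Z) and lithiated 1,1-dimethylallene.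
5. Ring order: butenolide (closed in step 8, opened in step 9), then the eleven-membered carbocycle (step 12); no other ring is made.

Key step: step 12

Remark (assumption on catalyst sense): (R,R)-(salen)Co(OAc) is taken to leave the (S)-epoxide 10, by analogy with related cases; if the sense proves opposite on this substrate, the antipodal catalyst is used and nothing else changes. The enantiomer of the SEGPHOS iridium catalyst is chosen so that the Re face of the C1 aldehyde is attacked.

## Route

Step 1
Reactants: 1 prop-2-yn-1-ol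
Product: 3 (Z)-3-iodo-2-methylprop-2-en-1-ol, via alkenylmagnesium alkoxide 2 (not isolated)
Conditions: MeMgBr (2.5 equiv), CuI (10 mol%), Et2O/THF, 0 °C to rt; then I2 (1.2 equiv), −78 to 0 °C
Reagents that add atoms: methylmagnesium bromide C[Mg]Br; iodine II
Why: Copper-catalysed anti-carbomagnesiation of the propargylic alkoxide puts the methyl group on the future C7 and the metal on the future C6 cis to the CH2O group (five-membered magnesium alkoxide chelate 2), and iodinolysis with retention fixes the Z geometry of the later C6=C7 olefin.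

Step 2
Reactants: 3 (Z)-3-iodo-2-methylprop-2-en-1-ol
Product: 4 (Z)-3-bromo-1-iodo-2-methylprop-1-ene
Conditions: CBr4 (1.1 equiv), PPh3 (1.15 equiv), CH2Cl2, 0 °C
Reagents that add atoms: carbon tetrabromide BrC(Br)(Br)Br
Why: Appel bromination converts the primary allylic alcohol into the bromide under neutral conditions without touching the alkenyl iodide or the olefin geometry.

Step 3
Reactants: 4 (Z)-3-bromo-1-iodo-2-methylprop-1-ene; 5 3-methylbuta-1,2-diene
Product: 7 (Z)-1-iodo-2,6-dimethylhepta-1,4,5-triene, via 3-methylbuta-1,2-dienyllithium 6 (not isolated)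
Conditions: 5 (1.3 equiv), n-BuLi (1.2 equiv), THF, −78 to −30 °C; then 4, −78 to 0 °C
Reagents that add atoms: none
Why: The allenyllithium 6 (deprotonation of the only sp2 C–H of 5) should be alkylated at its metal-bearing carbon by SN2 displacement of the primary allylic bromide, since attack through the dimethyl-substituted end would build a quaternary propargylic centre; this forms C8–C9 and installs the 1,1-dimethylallene that later acts as the latent tertiary nucleophile.

Step 4
Reactants: 8 2-methyl-2-vinyl-1,3-dioxolane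
Product: 9 racemic 2-methyl-2-(oxiran-2-yl)-1,3-dioxolane
Conditions: mCPBA (1.3 equiv), NaHCO3, CH2Cl2, reflux
Reagents that add atoms: mCPBA OOC(=O)c1cccc(Cl)c1
Why: Prilezhaev epoxidation of the terminal olefin, with the ketal masking the methyl ketone that becomes C3 and its methyl group.

Step 5
Reactants: 9 racemic 2-methyl-2-(oxiran-2-yl)-1,3-dioxolane
Product: 10 (S)-2-methyl-2-(oxiran-2-yl)-1,3-dioxolane
Conditions: (R,R)-(salen)Co(OAc) (0.5 mol%; salen = N,N'-bis(3,5-di-tert-butylsalicylidene)cyclohexane-1,2-diamine dianion), H2O (0.55 equiv), neat, 0 °C to rt; distillation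
Reagents that add atoms: none
Why: Hydrolytic kinetic resolution of the terminal epoxide should hydrolyse the R enantiomer and leave (S)-10, which carries the future C4 stereocentre (no bond to this carbon is broken later).

Step 6
Reactants: 7 (Z)-1-iodo-2,6-dimethylhepta-1,4,5-triene; 10 (S)-2-methyl-2-(oxiran-2-yl)-1,3-dioxolane
Product: 12 (1S,3Z)-4,8-dimethyl-1-(2-methyl-1,3-dioxolan-2-yl)nona-3,6,7-trien-1-ol, via alkenylmagnesium chloride 11 (not isolated)
Conditions: 7, iPrMgCl·LiCl (1.1 equiv), THF, 0 °C to rt; then CuI (10 mol%), 10 (0.9 equiv), −30 to 0 °C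
Reagents that add atoms: none
Why: Iodine–magnesium exchange proceeds with retention at the alkenyl carbon, and copper-catalysed SN2 opening of the epoxide at its unhindered CH2 terminus forms C5–C6 without touching C4, so the S configuration of 10 is carried into the carbinol.

Step 7
Reactants: 12 (1S,3Z)-4,8-dimethyl-1-(2-methyl-1,3-dioxolan-2-yl)nona-3,6,7-trien-1-ol
Product: 13 (3S,5Z)-3-hydroxy-6,10-dimethylundeca-5,8,9-trien-2-one
Conditions: 1 M aq. HCl/THF (1:4), rt
Reagents that add atoms: water O
Why: Mild acid hydrolysis of the dioxolane unveils the methyl ketone, while the trisubstituted olefin and the allene should not be protonated by dilute acid at room temperature.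

Step 8
Reactants: 13 (3S,5Z)-3-hydroxy-6,10-dimethylundeca-5,8,9-trien-2-one
Product: 15 (5S)-5-[(2Z)-3,7-dimethylocta-2,5,6-trien-1-yl]-4-methylfuran-2(5H)-one, via acyl phosphorane 14 (not isolated)
Conditions: Ph3P=C=C=O (1.3 equiv), toluene, 110 °C
Reagents that add atoms: ketenylidenetriphenylphosphorane O=C=C=P(c1ccccc1)(c1ccccc1)c1ccccc1
Why: Addition of the hydroxyl group to the ketene unit gives acyl phosphorane 14, whose intramolecular Wittig reaction with the neighbouring methyl ketone closes the butenolide, a temporary ring that locks the future C2=C3 olefin as Z under near-neutral conditions that should spare the C4 stereocentre.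

Step 9
Reactants: 15 (5S)-5-[(2Z)-3,7-dimethylocta-2,5,6-trien-1-yl]-4-methylfuran-2(5H)-one
Product: 16 (2Z,4S,6Z)-3,7,11-trimethyldodeca-2,6,9,10-tetraene-1,4-diol
Conditions: iBu2AlH (3.5 equiv), CH2Cl2, −78 to 0 °C; aq. potassium sodium tartrate
Reagents that add atoms: none
Why: Exhaustive 1,2-reduction of the unsaturated lactone (via the lactol) opens the temporary ring to the (Z)-2-ene-1,4-diol, with the C2=C3 geometry inherited from the ring and C4 untouched.

Step 10
Reactants: 16 (2Z,4S,6Z)-3,7,11-trimethyldodeca-2,6,9,10-tetraene-1,4-diol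
Product: 17 (2Z,4S,6Z)-1,4-bis(tert-butyldimethylsilyloxy)-3,7,11-trimethyldodeca-2,6,9,10-tetraene
Conditions: TBSCl (2.5 equiv), imidazole (5 equiv), DMF, rt
Reagents that add atoms: tert-butyldimethylsilyl chloride CC(C)(C)[Si](C)(C)Cl
Why: Imidazole-promoted silylation protects both hydroxyl groups.

Step 11
Reactants: 17 (2Z,4S,6Z)-1,4-bis(tert-butyldimethylsilyloxy)-3,7,11-trimethyldodeca-2,6,9,10-tetraene
Product: 18 (2Z,4S,6Z)-4-(tert-butyldimethylsilyloxy)-3,7,11-trimethyldodeca-2,6,9,10-tetraen-1-ol
Conditions: HF·pyridine, pyridine/THF, 0 °C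
Reagents that add atoms: none
Why: Buffered HF·pyridine cleaves the primary allylic silyl ether much faster than the hindered secondary one, which frees only O1 for the redox-triggered cyclisation and keeps O4 blocked.

Step 12
Reactants: 18 (2Z,4S,6Z)-4-(tert-butyldimethylsilyloxy)-3,7,11-trimethyldodeca-2,6,9,10-tetraen-1-ol
Product: 20 (1S,2Z,4S,6Z,9E)-4-(tert-butyldimethylsilyloxy)-3,7,11,11-tetramethylcycloundeca-2,6,9-trien-1-ol, via transient (2Z)-enal 19 (not isolated)
Conditions: [Ir(cod)Cl]2 (5 mol%), SEGPHOS (10 mol%, the enantiomer that gives the (1S) product), 4-cyano-3-nitrobenzoic acid (10 mol%), allyl acetate (10 mol%), Cs2CO3 (20 mol%), THF, 100 °C, 1 h (catalyst formation); then toluene, 70 °C, 18 added by syringe pump over 12 h to 2 mM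
Reagents that add atoms: none
Why: Proposed new method: the iridium alkoxide of 18 should undergo β-hydride elimination to the (2Z)-enal 19 and an iridium hydride, which adds across the less hindered C9=C10 bond of the allene (hydrogen to the central carbon C10) to give an allyliridium bound at the secondary carbon C9; carbonyl addition through the γ-carbon C11 in a closed six-membered chair then forms C1–C11, and alkoxide exchange with fresh 18 turns the cycle over, so 18 is simply isomerised to 20 (the C1 hydrogen ends on C10). The closest known reaction is the intermolecular iridium-catalysed transfer-hydrogenative reverse prenylation of primary alcohols, allylic ones included, with 1,1-dimethylallene; new here are the intramolecular, macrocyclising mode and the trisubstituted allene. The eleven-membered carbocycle closes in an 11-exo-trig mode at the carbonyl with allylic transposition, so that C9, C10 and C11 all become ring atoms and C11 becomes the quaternary gem-dimethyl carbon. The new C1 stereocentre is set by the chiral bisphosphine of the cyclometallated catalyst (Re-face attack, catalyst control as in the intermolecular reaction), and the C9=C10 geometry (E expected from a pseudo-equatorial chain) does not matter because this olefin is saturated in step 13. The step needs ring closure over oligomerisation (high dilution, slow addition, and the two Z-trisubstituted olefins C2=C3 and C6=C7 that bend the chain and bring C1 near C11), reaction of the primary alcohol and of the allene only (the silyl ether on O4 prevents lactol formation and iridium hydrides do not add to the trisubstituted olefins), and bond formation at the more substituted allyl terminus, which is the normal course for this catalyst type.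

Step 13
Reactants: 20 (1S,2Z,4S,6Z,9E)-4-(tert-butyldimethylsilyloxy)-3,7,11,11-tetramethylcycloundeca-2,6,9-trien-1-ol
Product: 21 (1S,2Z,4S,6Z)-4-(tert-butyldimethylsilyloxy)-3,7,11,11-tetramethylcycloundeca-2,6-dien-1-ol
Conditions: 2-nitrobenzenesulfonylhydrazide (4 equiv), Et3N (8 equiv), CH2Cl2, rt
Reagents that add atoms: none
Why: Diimide generated in situ transfers H2 in a concerted syn fashion and should reduce the 1,2-disubstituted E olefin much faster than the two trisubstituted Z olefins, which removes the unsaturation that the allyl nucleophile left at C9–C10.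

Step 14
Reactants: 21 (1S,2Z,4S,6Z)-4-(tert-butyldimethylsilyloxy)-3,7,11,11-tetramethylcycloundeca-2,6-dien-1-ol
Product: 22 (1S,2Z,4S,6Z)-3,7,11,11-tetramethylcycloundeca-2,6-diene-1,4-diol
Conditions: Bu4NF (2 equiv), THF, 0 °C to rt
Reagents that add atoms: none
Why: Fluoride cleaves the secondary silyl ether to give the 1,4-diol.

Step 15
Reactants: 22 (1S,2Z,4S,6Z)-3,7,11,11-tetramethylcycloundeca-2,6-diene-1,4-diol; 23 4-acetoxybenzoyl chloride
Product: 24 (1S,2Z,4S,6Z)-1-hydroxy-3,7,11,11-tetramethylcycloundeca-2,6-dien-4-yl 4-acetoxybenzoate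
Conditions: 23 (1.05 equiv), pyridine (3 equiv), DMAP (5 mol%), CH2Cl2, −20 to 0 °C
Reagents that add atoms: none
Why: DMAP-catalysed acylation should discriminate the two secondary allylic hydroxyls sterically, since O4 has a CH2 neighbour whereas O1 is neopentylic (next to the quaternary C11), so one equivalent of acid chloride at low temperature should esterify O4 only.

Step 16
Reactants: 24 (1S,2Z,4S,6Z)-1-hydroxy-3,7,11,11-tetramethylcycloundeca-2,6-dien-4-yl 4-acetoxybenzoate
Product: 25 (1S,2Z,4S,6Z)-1-hydroxy-3,7,11,11-tetramethylcycloundeca-2,6-dien-4-yl 4-hydroxybenzoate (target)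
Conditions: K2CO3 (0.2 equiv), MeOH, 0 °C
Reagents that add atoms: none
Why: The phenolic acetate is far more electrophilic than the alkyl benzoate, so catalytic carbonate in methanol should remove it by transesterification, and the phenoxide formed further deactivates the benzoate toward methanolysis.

## Compound list

1 | prop-2-yn-1-ol | OCC#C | starting material
2 | (Z)-alkenylmagnesium alkoxide from anti-carbomagnesiation (not isolated) | Br[Mg]OC/C(C)=C\[Mg]Br | intermediate
3 | (Z)-3-iodo-2-methylprop-2-en-1-ol | OC/C(C)=C\I | intermediate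
4 | (Z)-3-bromo-1-iodo-2-methylprop-1-ene | BrC/C(C)=C\I | intermediate
5 | 3-methylbuta-1,2-diene | CC(C)=C=C | starting material
6 | 3-methylbuta-1,2-dienyllithium (not isolated) | [Li]C=C=C(C)C | intermediate
7 | (Z)-1-iodo-2,6-dimethylhepta-1,4,5-triene | I/C=C(C)\CC=C=C(C)C | intermediate
8 | 2-methyl-2-vinyl-1,3-dioxolane | C=CC1(C)OCCO1 | starting material
9 | racemic 2-methyl-2-(oxiran-2-yl)-1,3-dioxolane | CC1(OCCO1)C1CO1 | intermediate
10 | (S)-2-methyl-2-(oxiran-2-yl)-1,3-dioxolane | CC1(OCCO1)[C@@H]1CO1 | intermediate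
11 | (Z)-alkenylmagnesium chloride from 7 (not isolated) | Cl[Mg]/C=C(C)\CC=C=C(C)C | intermediate
12 | (1S,3Z)-4,8-dimethyl-1-(2-methyl-1,3-dioxolan-2-yl)nona-3,6,7-trien-1-ol | CC1(OCCO1)[C@@H](O)C/C=C(C)\CC=C=C(C)C | intermediate
13 | (3S,5Z)-3-hydroxy-6,10-dimethylundeca-5,8,9-trien-2-one | CC(=O)[C@@H](O)C/C=C(C)\CC=C=C(C)C | intermediate
14 | (3S,5Z)-6,10-dimethyl-2-oxoundeca-5,8,9-trien-3-yl (triphenylphosphoranylidene)acetate (not isolated) | CC(=O)[C@@H](OC(=O)C=P(c1ccccc1)(c1ccccc1)c1ccccc1)C/C=C(C)\CC=C=C(C)C | intermediate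
15 | (5S)-5-[(2Z)-3,7-dimethylocta-2,5,6-trien-1-yl]-4-methylfuran-2(5H)-one | CC1=CC(=O)O[C@H]1C/C=C(C)\CC=C=C(C)C | intermediate
16 | (2Z,4S,6Z)-3,7,11-trimethyldodeca-2,6,9,10-tetraene-1,4-diol | OC/C=C(C)\[C@@H](O)C/C=C(C)\CC=C=C(C)C | intermediate
17 | (2Z,4S,6Z)-1,4-bis(tert-butyldimethylsilyloxy)-3,7,11-trimethyldodeca-2,6,9,10-tetraene | CC(C)(C)[Si](C)(C)OC/C=C(C)\[C@@H](O[Si](C)(C)C(C)(C)C)C/C=C(C)\CC=C=C(C)C | intermediate
18 | (2Z,4S,6Z)-4-(tert-butyldimethylsilyloxy)-3,7,11-trimethyldodeca-2,6,9,10-tetraen-1-ol | OC/C=C(C)\[C@@H](O[Si](C)(C)C(C)(C)C)C/C=C(C)\CC=C=C(C)C | intermediate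
19 | (2Z,4S,6Z)-4-(tert-butyldimethylsilyloxy)-3,7,11-trimethyldodeca-2,6,9,10-tetraenal (not isolated) | O=C/C=C(C)\[C@@H](O[Si](C)(C)C(C)(C)C)C/C=C(C)\CC=C=C(C)C | intermediate
20 | (1S,2Z,4S,6Z,9E)-4-(tert-butyldimethylsilyloxy)-3,7,11,11-tetramethylcycloundeca-2,6,9-trien-1-ol | C/C1=C/C[C@H](O[Si](C)(C)C(C)(C)C)/C(C)=C\[C@H](O)C(C)(C)/C=C/C1 | intermediate
21 | (1S,2Z,4S,6Z)-4-(tert-butyldimethylsilyloxy)-3,7,11,11-tetramethylcycloundeca-2,6-dien-1-ol | C/C1=C/C[C@H](O[Si](C)(C)C(C)(C)C)/C(C)=C\[C@H](O)C(C)(C)CCC1 | intermediate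
22 | (1S,2Z,4S,6Z)-3,7,11,11-tetramethylcycloundeca-2,6-diene-1,4-diol | C/C1=C/C[C@H](O)/C(C)=C\[C@H](O)C(C)(C)CCC1 | intermediate
23 | 4-acetoxybenzoyl chloride | CC(=O)Oc1ccc(cc1)C(Cl)=O | starting material
24 | (1S,2Z,4S,6Z)-1-hydroxy-3,7,11,11-tetramethylcycloundeca-2,6-dien-4-yl 4-acetoxybenzoate | C/C1=C/C[C@H](OC(=O)c2ccc(OC(C)=O)cc2)/C(C)=C\[C@H](O)C(C)(C)CCC1 | intermediate
25 | (1S,2Z,4S,6Z)-1-hydroxy-3,7,11,11-tetramethylcycloundeca-2,6-dien-4-yl 4-hydroxybenzoate | C/C1=C/C[C@H](OC(=O)c2ccc(O)cc2)/C(C)=C\[C@H](O)C(C)(C)CCC1 | target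

## Step count and risks

Total steps: 16. Longest linear sequence: 14 steps (steps 1–3 and 6–16, from prop-2-yn-1-ol); steps 4–5 form the epoxide branch.

Steps most likely to fail:

1. Step 12 (proposed new method). What may go wrong: intermolecular carbonyl addition giving oligomers; isomerisation of the allene to a 1,3-diene by β-hydride loss from the allyliridium; hydrogen transfer to the allene without C–C bond formation; or a ring-forming transition state that overrides the ligand. Fallback (stoichiometric chromium umpolung, known chemistry), setting out from 18: hydroboration of the allene with 9-BBN (2.2 equiv, THF, 0 °C; boron at C9, hydrogen at C10) and oxidation with NaBO3 should give (2Z,4S,6Z)-4-(tert-butyldimethylsilyloxy)-3,7,11-trimethyldodeca-2,6,10-triene-1,9-diol F1 (C9 epimers, of no consequence). TEMPO (cat.)/PhI(OAc)2 in CH2Cl2 should oxidise only the primary allylic hydroxyl to (2Z,4S,6Z)-4-(tert-butyldimethylsilyloxy)-9-hydroxy-3,7,11-trimethyldodeca-2,6,10-trienal F2. PPh3/CBr4 at −20 °C should give (2Z,4S,6Z)-9-bromo-4-(tert-butyldimethylsilyloxy)-3,7,11-trimethyldodeca-2,6,10-trienal F3 (in equilibrium with its tertiary allylic isomer; both give the same allylchromium). Slow addition of F3 to CrCl2 (8 equiv) in THF at high dilution (intramolecular Nozaki–Hiyama–Kishi allylation, γ-attack) should close C1–C11 and come back to the route at 20; stereocontrol at C1 would then rest on the substrate, and the C1 epimers would be separated at that stage.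

2. Step 15. What may go wrong: insufficient discrimination between O4 and O1 (bis-acylation or O1 ester) or 1,4-acyl migration across the Z olefin. Fallback (orthogonal protection in place of steric discrimination), setting out from 21: forcing Steglich esterification of the hindered O1 with levulinic acid (DCC, DMAP, CH2Cl2, rt) should give (1S,2Z,4S,6Z)-4-(tert-butyldimethylsilyloxy)-3,7,11,11-tetramethylcycloundeca-2,6-dien-1-yl 4-oxopentanoate F4. HF·pyridine in THF should remove the silyl ether without acyl migration to give (1S,2Z,4S,6Z)-4-hydroxy-3,7,11,11-tetramethylcycloundeca-2,6-dien-1-yl 4-oxopentanoate F5. Acylation with 23 (pyridine, DMAP) should give (1S,2Z,4S,6Z)-4-(4-acetoxybenzoyloxy)-3,7,11,11-tetramethylcycloundeca-2,6-dien-1-yl 4-oxopentanoate F6. Hydrazine acetate (N2H4·AcOH, pyridine/AcOH, rt) should then cleave the levulinate and the phenolic acetate together, which comes back to the route at 25.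

3. Step 13. What may go wrong: reduction of a trisubstituted ring olefin by excess diimide, or incomplete reduction of the hindered C9=C10 bond next to the quaternary carbon. Fallback (coordination-controlled catalytic hydrogenation in place of stoichiometric hydrogen transfer), setting out from 20: H2 (1 atm) over RhCl(PPh3)3 (10 mol%) in benzene/EtOH at rt, where trisubstituted olefins do not compete for the metal, should give the same dihydro compound and come back to the route at 21 (no new compound, F0).

## Further compounds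

F1 | step 12 | (2Z,4S,6Z)-4-(tert-butyldimethylsilyloxy)-3,7,11-trimethyldodeca-2,6,10-triene-1,9-diol (C9 epimers) | OC/C=C(C)\[C@@H](O[Si](C)(C)C(C)(C)C)C/C=C(C)\CC(O)C=C(C)C
F2 | step 12 | (2Z,4S,6Z)-4-(tert-butyldimethylsilyloxy)-9-hydroxy-3,7,11-trimethyldodeca-2,6,10-trienal (C9 epimers) | O=C/C=C(C)\[C@@H](O[Si](C)(C)C(C)(C)C)C/C=C(C)\CC(O)C=C(C)C
F3 | step 12 | (2Z,4S,6Z)-9-bromo-4-(tert-butyldimethylsilyloxy)-3,7,11-trimethyldodeca-2,6,10-trienal (C9 epimers) | O=C/C=C(C)\[C@@H](O[Si](C)(C)C(C)(C)C)C/C=C(C)\CC(Br)C=C(C)C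
F4 | step 15 | (1S,2Z,4S,6Z)-4-(tert-butyldimethylsilyloxy)-3,7,11,11-tetramethylcycloundeca-2,6-dien-1-yl 4-oxopentanoate | C/C1=C/C[C@H](O[Si](C)(C)C(C)(C)C)/C(C)=C\[C@H](OC(=O)CCC(C)=O)C(C)(C)CCC1
F5 | step 15 | (1S,2Z,4S,6Z)-4-hydroxy-3,7,11,11-tetramethylcycloundeca-2,6-dien-1-yl 4-oxopentanoate | C/C1=C/C[C@H](O)/C(C)=C\[C@H](OC(=O)CCC(C)=O)C(C)(C)CCC1
F6 | step 15 | (1S,2Z,4S,6Z)-4-(4-acetoxybenzoyloxy)-3,7,11,11-tetramethylcycloundeca-2,6-dien-1-yl 4-oxopentanoate | C/C1=C/C[C@H](OC(=O)c2ccc(OC(C)=O)cc2)/C(C)=C\[C@H](OC(=O)CCC(C)=O)C(C)(C)CCC1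
F0 | step 13 | none | none
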